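## The problem

The target **23** is a (2S)-flavanone: benzene ring A is fused to dihydropyranone ring C, and C2 of ring C carries aryl ring B. Positions are numbered as in the flavanone (O1, C2, C3, C4, C4a, C5 to C8, C8a; ring B primed), also for open-chain intermediates. Ring A is fully differentiated (5-OH hydrogen-bonded to the C4 carbonyl, 6-prenyl, 7-OMe, 8-H). Ring B carries a geranyl group at C2', wedged between C1' and the 3'-OH, so each ring needs a C-allylation whose position cannot be left to chance. C2 is the only stereocentre, so nothing in the molecule can relay to it and it must be set by a catalyst. Once ring C exists, base can open O1–C2 by retro-oxa-Michael reaction to an achiral 2'-hydroxychalcone; the open-chain β-hydroxy ketone is no safer, because base cleaves it by retro-aldol reaction or dehydrates it. The prenyl and geranyl olefins rule out hydrogenation, ozonolysis, electrophilic halogen and strong protic or Lewis acids (ortho-allyl phenols cyclise to chromans), which limits how the two phenols can be unmasked. The enabling feature is the place of O1: it sits on C8a, ortho to C4a, the carbon that carries C4. A C4–C3–C2 chain with a hydroxyl on C2 therefore lies six atoms around from a leaving group on C8a, and ring C can be closed by making O1–C8a while the C2–O bond, and with it the configuration, is left alone.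

## Retrosynthesis

**23 ⇒ 22 ⇒ 21 (O–MOM bonds, C4 oxidation level).** The two phenols are carried as methoxymethyl ethers and the C4 carbonyl as a secondary alcohol. Methoxymethyl ethers survive organolithium, hydroxide, borohydride and hot carbonate, and leave in dilute acid that prenylated flavanones tolerate; the C5 ether in **22** is further activated by the peri carbonyl. Carrying C4 as the alcohol **21** keeps every base-sensitive carbonyl relationship out of the ring-closing step. The forward oxidation has only to be neutral enough not to open ring C.

**21 ⇒ 20 (O1–C8a).** Cutting the aryl ether on the ring A side, and not O1–C2, means the forward step never breaks a bond to the stereocentre. The neighbouring cut at O1–C2 would call for an equilibrating oxa-Michael addition or a substitution with inversion at a benzylic carbon next to an electron-rich arene. Precursor **20** is an acyclic syn-1,3-diol with a bromide on C8a: one ring fewer, and its stereocentres are made by well-understood acyclic chemistry. The forward reaction must join the C2 oxygen to C8a in the presence of a second free carbinol and of four ether groups.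

**20 ⇒ 19 (C4–H).** The C4 carbinol comes from the ketone of β-hydroxy ketone **19** by chelation-controlled hydride delivery. The C4 configuration is deleted later, so it need only be uniform; the syn mode is chosen because it is the most dependable for β-hydroxy ketones.

**19 ⇒ 17 (C2–O).** The (S)-carbinol is traced to the enone **17** by formal enantioselective hydration of Cα=Cβ, done as copper-catalysed conjugate borylation and stereoretentive C–B oxidation. The neighbouring cut, C2–C3 by a direct asymmetric aldol addition of the enolate of **8** to **16**, is one step shorter. It relies, however, on methyl-ketone boron enolates, whose enantioselectivity is characteristically modest, and it forms **19** under conditions in which the aldol is reversible. Separating C–C bond formation from the stereo-defining event puts the latter on a flat, well-behaved enone.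

**17 ⇒ 8 + 16 (C2–C3 as Cα=Cβ).** A Claisen–Schmidt condensation joins two fragments of similar size. Only **8** can enolise and only **16** is an electrophile, so no selectivity is asked beyond E geometry, which conjugation supplies.

**8 ⇒ 7 ⇒ 6 ⇒ 5 ⇒ 3 + 4; 3 ⇒ 2 ⇒ 1 (ring A).**
- The bromine of **1** is the future C8a leaving group and is present from the start.
- The acetyl group (C4a–C4) enters by Friedel–Crafts acylation para to one methoxy group, giving **2**. The ketone then directs cleavage of its ortho methyl ether to give **3**, which frees exactly the oxygen that becomes O5.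
- That oxygen delivers the prenyl group to C6 by way of the 1,1-dimethylpropargyl ether **5**, its semi-hydrogenation product **6**, and a Claisen shift to **7**. The only ortho position open to the rearrangement is C6, so no regiochemical choice arises.
- Protection gives **8**.

**16 ⇒ 15 ⇒ 11 + 12; 11 ⇒ 10 ⇒ 9 (ring B).** The aryl–geranyl bond is cut. The bromide of **9** already marks C2' between the formyl and hydroxyl groups, so position is again fixed by the starting material and not by a directing effect. Acetal **10** and its methoxymethyl ether **11** make the ring compatible with bromine–lithium exchange (aryllithium **13**, arylcopper **14**). Coupling with geranyl bromide **12** must occur at the primary carbon without touching the E olefin, giving **15**, whose acetal is hydrolysed to **16** on work-up.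

## Roads not taken

**Alternative 1: ring B by cycloaddition.** The cut is through ring B itself (C2'–C3' and C1'–C6'). 3-Methoxyfuran **A2** adds to methyl (5E)-6,10-dimethylundeca-5,9-dien-2-ynoate **A3** in a [4+2] cycloaddition, and the oxygen bridge opens with aromatisation to methyl 2-geranyl-3-hydroxy-4-methoxybenzoate **A1**.
- Merits: all four ring B substituents are placed by the polarity match of the two components, and the geranyl group is never exposed to an aryl-metal coupling, so a branched SN2' isomer cannot form. In that one respect it is better than the chosen geranylation.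
- Weak points: β-alkyl propiolates are sluggish dienophiles toward furans and the adducts revert. The acid needed to open the bridge threatens the 1,5-diene of the geranyl chain. **A2** is a speciality diene. **A1** still needs phenol protection and adjustment of the ester to the aldehyde level of **16**.
- Comparison: it solves only the ring B sub-problem; the stereocentre and ring C would still need steps 9 to 14. The chosen plan sets against it a three-step path to **16** from a bromophenol whose substitution pattern is already fixed, and a boronate coupling held in reserve for the SN2' question.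

**Alternative 2: Petasis–Ferrier rearrangement.** The cut is C2–C3. A confined chiral Brønsted acid of the imidodiphosphorimidate type ionises the C2–O(enol) bond of the 4-methylene-1,3-benzodioxine **A5**. The enol carbon then adds to the aryloxycarbenium ion within the ion pair, giving the (2S)-5,7-dimethoxy-6-prenylflavanone **A4** with the ring B methoxymethyl ether.
- Merits: the C–C bond, ring C and the stereocentre arise in one catalytic step at the correct oxidation level, with no halogen and no redox shuttle. If it worked it would be the shorter synthesis.
- Weak points: the cation is benzylic to a ring with a para methoxy group, so it is long-lived and loosely paired, which works against face control. The geranyl olefin sits five atoms from the cationic carbon and can trap it. A strong acid must coexist with two allyl groups and an aryl acetal. The enantioselective variant is untested on 2-aryl enol acetals of this kind. The 5-methyl ether of **A4** would also have to be cleaved selectively with a boron trihalide, which prenylated phenols do not tolerate well.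
- Comparison: the chosen plan is longer, but every step is an established reaction class and the stereocentre is never again at a reacting carbon once set.

**Alternative 3: carbonylative annulation, then asymmetric reduction.** The cuts are C4a–C4, C4–C3 and O1–C2. Zerovalent palladium formed from PdCl2(PPh3)2 inserts into the C–I bond of 2-iodo-3,5-dimethoxy-4-prenylphenol **A8** and takes up carbon monoxide. It then couples with the ring B alkyne **A7**, and the phenol closes onto the ynone to give the flavone **A6**.
- Merits: it is the most convergent assembly of the skeleton, and **A6** is robust, achiral and easy to purify. In convergence and in reliability of the skeleton-forming step it is better than the chosen plan.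
- Weak points: the only stereocentre must then be made by enantioselective 1,4-reduction of a 2-arylchromone whose aryl group is ortho-substituted and electron-rich. This is a much less developed reaction than reduction of 2-alkylchromones. Hydrogenation catalysts would also touch the prenyl and geranyl olefins. The basic hydride medium can reopen the product **A4** by retro-oxa-Michael reaction. **A7** costs an extra homologation from **16**, **A8** needs a regioselective iodination, and the 5-methyl ether problem of Alternative 2 returns.
- Comparison: the chosen plan makes the stereocentre on an acyclic enone by a well-behaved reaction and then only carries it.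

Key step: step 12

Remarks on the chemistry:
- Abbreviations: prenyl = 3-methylbut-2-en-1-yl; geranyl = (2E)-3,7-dimethylocta-2,6-dien-1-yl; MOM = methoxymethyl.
- Assumption: 2-bromo-3-hydroxy-4-methoxybenzaldehyde **9** is taken as a catalogue compound; it is otherwise the known product of ring bromination of isovanillin.
- Assumption: the facial sense of the Josiphos-ligated boryl copper catalyst on enone **17** is not predicted here. The ligand antipode that borylates the si face of C2 is the one meant in step 10, and the configuration of **19** is to be checked by Mosher ester analysis before material is committed.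

## Steps

Step 1
Reactants: 1 1-bromo-3,5-dimethoxybenzene
Product: 3 1-(2-bromo-6-hydroxy-4-methoxyphenyl)ethanone, via 1-(2-bromo-4,6-dimethoxyphenyl)ethanone 2 (not isolated)
Conditions: AcCl, AlCl3 (3 equiv), CH2Cl2, 0 °C, then 40 °C; aq HCl work-up
Reagents that add atoms: acetyl chloride, CC(=O)Cl
Why: Friedel–Crafts acylation goes para to one methoxy group and ortho to the other (the site between the two methoxy groups is the more hindered); the AlCl3 chelate of the new ketone then cleaves only the ortho methyl ether, freeing the future O5.

Step 2
Reactants: 3 1-(2-bromo-6-hydroxy-4-methoxyphenyl)ethanone; 4 3-chloro-3-methylbut-1-yne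
Product: 5 1-[2-bromo-4-methoxy-6-(2-methylbut-3-yn-2-yloxy)phenyl]ethanone
Conditions: CuCl2·2H2O (1 mol %), DBU, MeCN, 0 °C to rt
Reagents that add atoms: none
Why: Copper-catalysed O-alkylation of a phenol with a tertiary propargylic chloride: the copper acetylide ionises to a stabilised propargyl/allenylidene electrophile that the phenoxide captures at the tertiary carbon, the standard entry to 1,1-dimethylpropargyl aryl ethers.

Step 3
Reactants: 5 1-[2-bromo-4-methoxy-6-(2-methylbut-3-yn-2-yloxy)phenyl]ethanone
Product: 6 1-[2-bromo-4-methoxy-6-(2-methylbut-3-en-2-yloxy)phenyl]ethanone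
Conditions: H2 (1 atm), Pd/CaCO3 poisoned with Pb(OAc)2, quinoline, EtOAc, rt
Reagents that add atoms: none
Why: Lindlar semi-hydrogenation stops at the terminal alkene; the poisoned palladium surface does not hydrogenolyse the aryl bromide.

Step 4
Reactants: 6 1-[2-bromo-4-methoxy-6-(2-methylbut-3-en-2-yloxy)phenyl]ethanone
Product: 7 1-(6-bromo-2-hydroxy-4-methoxy-3-prenylphenyl)ethanone
Conditions: N,N-diethylaniline, 130 °C
Reagents that add atoms: none
Why: Aromatic Claisen rearrangement: the [3,3] shift turns the 1,1-dimethylallyl unit into a prenyl group and can only end at the one free ortho carbon (future C6), since the other ortho carbon bears the acetyl group and cannot rearomatise.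

Step 5
Reactants: 7 1-(6-bromo-2-hydroxy-4-methoxy-3-prenylphenyl)ethanone
Product: 8 1-[6-bromo-4-methoxy-2-(methoxymethoxy)-3-prenylphenyl]ethanone
Conditions: NaH, MOMCl, DMF, 0 °C to rt
Reagents that add atoms: chloromethyl methyl ether, COCCl
Why: Williamson-type O-alkylation: the sodium phenoxide forms before the ketone enolises and is alkylated on oxygen by the hard electrophile; NaH is used because the phenol is hydrogen-bonded and flanked on both sides.

Step 6
Reactants: 9 2-bromo-3-hydroxy-4-methoxybenzaldehyde
Product: 10 2-bromo-3-(dimethoxymethyl)-6-methoxyphenol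
Conditions: HC(OMe)3, p-TsOH·H2O (cat.), MeOH, rt; Et3N quench
Reagents that add atoms: trimethyl orthoformate, COC(OC)OC; methanol, CO
Why: Acid-catalysed acetalisation with orthoformate as water scavenger; the acetal masks the aldehyde against the organolithium of step 8 and is installed before the MOM group so that no aryl MOM ether meets acidic methanol.

Step 7
Reactants: 10 2-bromo-3-(dimethoxymethyl)-6-methoxyphenol
Product: 11 2-bromo-1-(dimethoxymethyl)-4-methoxy-3-(methoxymethoxy)benzene
Conditions: MOMCl, i-Pr2NEt, CH2Cl2, 0 °C to rt
Reagents that add atoms: chloromethyl methyl ether, COCCl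
Why: O-alkylation of the acidic ortho-bromophenol under amine base; the dimethyl acetal is stable to these basic conditions.

Step 8
Reactants: 11 2-bromo-1-(dimethoxymethyl)-4-methoxy-3-(methoxymethoxy)benzene; 12 geranyl bromide [(2E)-1-bromo-3,7-dimethylocta-2,6-diene]
Product: 16 2-geranyl-4-methoxy-3-(methoxymethoxy)benzaldehyde, via aryllithium 13 (not isolated), via arylcopper 14 (not isolated), via geranylated dimethyl acetal 15 (not isolated)
Conditions: n-BuLi, THF, −78 °C; CuBr·SMe2, −78 to −40 °C; 12, −40 to 0 °C; then 0.5 M aq HCl, THF, 0 °C to rt
Reagents that add atoms: water, O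
Why: Bromine–lithium exchange at −78 °C outruns any attack on the acetal and gives an aryllithium held between two chelating oxygens; the derived arylcopper substitutes the allylic bromide at its primary carbon (SN2, not SN2') with the E olefin intact. Dilute acid then hydrolyses the very labile electron-rich benzaldehyde dimethyl acetal while the aryl MOM ether survives.

Step 9
Reactants: 8 1-[6-bromo-4-methoxy-2-(methoxymethoxy)-3-prenylphenyl]ethanone; 16 2-geranyl-4-methoxy-3-(methoxymethoxy)benzaldehyde
Product: 17 (2E)-1-[6-bromo-4-methoxy-2-(methoxymethoxy)-3-prenylphenyl]-3-[2-geranyl-4-methoxy-3-(methoxymethoxy)phenyl]prop-2-en-1-one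
Conditions: KOH, EtOH, rt
Reagents that add atoms: none
Why: Claisen–Schmidt condensation: only 8 can enolise and only 16 is an electrophile, and E1cB loss of water gives the conjugated E enone; aryl bromide, MOM ethers and isolated olefins are inert to hydroxide.

Step 10
Reactants: 17 (2E)-1-[6-bromo-4-methoxy-2-(methoxymethoxy)-3-prenylphenyl]-3-[2-geranyl-4-methoxy-3-(methoxymethoxy)phenyl]prop-2-en-1-one
Product: 19 (3S)-1-[6-bromo-4-methoxy-2-(methoxymethoxy)-3-prenylphenyl]-3-[2-geranyl-4-methoxy-3-(methoxymethoxy)phenyl]-3-hydroxypropan-1-one, via (S)-β-pinacolboryl ketone 18 (not isolated)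
Conditions: CuCl (5 mol %), NaOt-Bu (10 mol %), Josiphos ligand 1-[2-(diphenylphosphino)ferrocenyl]ethyldicyclohexylphosphine (6 mol %, antipode as in the remark), B2pin2, MeOH (2 equiv), THF, rt; then NaBO3·4H2O, THF/H2O, rt
Reagents that add atoms: bis(pinacolato)diboron (boron and pinacolate of 18 only), CC1(C)OB(OC1(C)C)B1OC(C)(C)C(C)(C)O1; sodium perborate (the hydroxyl oxygen of 19), [Na+].[O-]OB=O
Why: Copper-catalysed asymmetric conjugate borylation: the ligated Cu–Bpin species adds across Cα=Cβ with boron on the si face of the β-carbon under control of the chiral bisphosphine, and methanol protonates the copper enolate. Perborate then replaces C–B by C–O with retention, so the (S)-carbinol is set by the catalyst alone; the aryl bromide and the unactivated olefins do not react with boryl copper at room temperature.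

Step 11
Reactants: 19 (3S)-1-[6-bromo-4-methoxy-2-(methoxymethoxy)-3-prenylphenyl]-3-[2-geranyl-4-methoxy-3-(methoxymethoxy)phenyl]-3-hydroxypropan-1-one
Product: 20 (1R,3S)-1-[6-bromo-4-methoxy-2-(methoxymethoxy)-3-prenylphenyl]-3-[2-geranyl-4-methoxy-3-(methoxymethoxy)phenyl]propane-1,3-diol (1,3-syn)
Conditions: Et2BOMe, THF/MeOH (4:1), −78 °C; NaBH4, −78 °C; AcOH, then MeOH co-evaporation
Reagents that add atoms: none
Why: Narasaka–Prasad reduction: Et2BOMe ties hydroxyl and ketone into a six-membered boron chelate and external hydride adds axially, so the C2 centre directs the new C4 carbinol 1,3-syn (R). This centre only has to be uniform, as step 13 removes it.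

Step 12
Reactants: 20 (1R,3S)-1-[6-bromo-4-methoxy-2-(methoxymethoxy)-3-prenylphenyl]-3-[2-geranyl-4-methoxy-3-(methoxymethoxy)phenyl]propane-1,3-diol
Product: 21 (2S,4R)-2-[2-geranyl-4-methoxy-3-(methoxymethoxy)phenyl]-7-methoxy-5-(methoxymethoxy)-6-prenyl-3,4-dihydro-2H-chromen-4-ol (2,4-trans)
Conditions: CuI (10 mol %), 3,4,7,8-tetramethyl-1,10-phenanthroline (20 mol %), Cs2CO3 (2 equiv), toluene, 110 °C
Reagents that add atoms: none
Why: Cs2CO3 deprotonates the C2 hydroxyl, and the phenanthroline-bound monovalent copper alkoxide activates the C8a–Br bond (oxidative addition to a transient trivalent aryl copper alkoxide), after which C–O reductive elimination forms O1–C8a. This is an intramolecular Ullmann-type etherification, the known copper-catalysed O-arylation of secondary benzylic alcohols by ortho-tethered aryl bromides that gives 2-arylchromans. Ring C closes as a six-membered ring in a 6-exo sense, the oxygen attacking the arene carbon whose bromide leaves outside the new ring. No stereocentre is created: C2 stays S because only its O–H bond is exchanged for O–aryl and the C2–O bond is never broken, and C4 is a spectator. The selectivity needed is between the two hydroxyls, and geometry secures it, since the C4 oxygen could reach C8a only through a four-membered ring. Copper alkoxides do not readily undergo β-hydride elimination, so the free C4 carbinol is not oxidised at the expense of the bromide as it could be on palladium. Working at the diol level removes the β-hydroxy ketone that hot carbonate would cleave by retro-aldol reaction or dehydrate. The 2,4-trans product can place the C2 aryl group equatorial, so no strain opposes closure.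

Step 13
Reactants: 21 (2S,4R)-2-[2-geranyl-4-methoxy-3-(methoxymethoxy)phenyl]-7-methoxy-5-(methoxymethoxy)-6-prenyl-3,4-dihydro-2H-chromen-4-ol
Product: 22 (2S)-2-[2-geranyl-4-methoxy-3-(methoxymethoxy)phenyl]-7-methoxy-5-(methoxymethoxy)-6-prenyl-2,3-dihydro-4H-chromen-4-one
Conditions: Dess–Martin periodinane, NaHCO3, CH2Cl2, 0 °C to rt
Reagents that add atoms: none
Why: Dess–Martin oxidation under bicarbonate buffer converts the benzylic secondary alcohol to the aryl ketone without acid or base strong enough to open ring C, so C2 is untouched; the periodinane does not attack the trisubstituted olefins.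

Step 14
Reactants: 22 (2S)-2-[2-geranyl-4-methoxy-3-(methoxymethoxy)phenyl]-7-methoxy-5-(methoxymethoxy)-6-prenyl-2,3-dihydro-4H-chromen-4-one
Product: 23 (2S)-2-(2-geranyl-3-hydroxy-4-methoxyphenyl)-5-hydroxy-7-methoxy-6-prenyl-2,3-dihydro-4H-chromen-4-one (CNP0241771.1)
Conditions: 3 M aq HCl, MeOH, 40 °C
Reagents that add atoms: none
Why: Acid-catalysed acetal exchange with methanol removes both MOM ethers, the C5 ether being activated by the peri carbonyl; dilute HCl at mild temperature is the usual way to unmask prenylated flavanones without hydrating or cyclising the olefins or opening ring C.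

## Compound list

1 | 1-bromo-3,5-dimethoxybenzene | COc1cc(Br)cc(OC)c1 | starting material
2 | 1-(2-bromo-4,6-dimethoxyphenyl)ethanone | CC(=O)c1c(Br)cc(OC)cc1OC | intermediate (not isolated)
3 | 1-(2-bromo-6-hydroxy-4-methoxyphenyl)ethanone | CC(=O)c1c(Br)cc(OC)cc1O | intermediate
4 | 3-chloro-3-methylbut-1-yne | CC(C)(Cl)C#C | starting material
5 | 1-[2-bromo-4-methoxy-6-(2-methylbut-3-yn-2-yloxy)phenyl]ethanone | CC(=O)c1c(Br)cc(OC)cc1OC(C)(C)C#C | intermediate
6 | 1-[2-bromo-4-methoxy-6-(2-methylbut-3-en-2-yloxy)phenyl]ethanone | CC(=O)c1c(Br)cc(OC)cc1OC(C)(C)C=C | intermediate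
7 | 1-(6-bromo-2-hydroxy-4-methoxy-3-prenylphenyl)ethanone | CC(=O)c1c(Br)cc(OC)c(CC=C(C)C)c1O | intermediate
8 | 1-[6-bromo-4-methoxy-2-(methoxymethoxy)-3-prenylphenyl]ethanone | CC(=O)c1c(Br)cc(OC)c(CC=C(C)C)c1OCOC | intermediate
9 | 2-bromo-3-hydroxy-4-methoxybenzaldehyde | COc1ccc(C=O)c(Br)c1O | starting material
10 | 2-bromo-3-(dimethoxymethyl)-6-methoxyphenol | COc1ccc(C(OC)OC)c(Br)c1O | intermediate
11 | 2-bromo-1-(dimethoxymethyl)-4-methoxy-3-(methoxymethoxy)benzene | COc1ccc(C(OC)OC)c(Br)c1OCOC | intermediate
12 | geranyl bromide, (2E)-1-bromo-3,7-dimethylocta-2,6-diene | CC(C)=CCC/C(C)=C/CBr | starting material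
13 | [6-(dimethoxymethyl)-3-methoxy-2-(methoxymethoxy)phenyl]lithium | [Li]c1c(C(OC)OC)ccc(OC)c1OCOC | intermediate (not isolated)
14 | [6-(dimethoxymethyl)-3-methoxy-2-(methoxymethoxy)phenyl]copper | [Cu]c1c(C(OC)OC)ccc(OC)c1OCOC | intermediate (not isolated)
15 | 1-(dimethoxymethyl)-2-geranyl-4-methoxy-3-(methoxymethoxy)benzene | COc1ccc(C(OC)OC)c(C/C=C(\C)CCC=C(C)C)c1OCOC | intermediate (not isolated)
16 | 2-geranyl-4-methoxy-3-(methoxymethoxy)benzaldehyde | COc1ccc(C=O)c(C/C=C(\C)CCC=C(C)C)c1OCOC | intermediate
17 | (2E)-1-[6-bromo-4-methoxy-2-(methoxymethoxy)-3-prenylphenyl]-3-[2-geranyl-4-methoxy-3-(methoxymethoxy)phenyl]prop-2-en-1-one | O=C(/C=C/c1ccc(OC)c(OCOC)c1C/C=C(\C)CCC=C(C)C)c1c(Br)cc(OC)c(CC=C(C)C)c1OCOC | intermediate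
18 | (3S)-1-[6-bromo-4-methoxy-2-(methoxymethoxy)-3-prenylphenyl]-3-[2-geranyl-4-methoxy-3-(methoxymethoxy)phenyl]-3-(4,4,5,5-tetramethyl-1,3,2-dioxaborolan-2-yl)propan-1-one | O=C(C[C@@H](c1ccc(OC)c(OCOC)c1C/C=C(\C)CCC=C(C)C)B1OC(C)(C)C(C)(C)O1)c1c(Br)cc(OC)c(CC=C(C)C)c1OCOC | intermediate (not isolated)
19 | (3S)-1-[6-bromo-4-methoxy-2-(methoxymethoxy)-3-prenylphenyl]-3-[2-geranyl-4-methoxy-3-(methoxymethoxy)phenyl]-3-hydroxypropan-1-one | O=C(C[C@@H](c1ccc(OC)c(OCOC)c1C/C=C(\C)CCC=C(C)C)O)c1c(Br)cc(OC)c(CC=C(C)C)c1OCOC | intermediate
20 | (1R,3S)-1-[6-bromo-4-methoxy-2-(methoxymethoxy)-3-prenylphenyl]-3-[2-geranyl-4-methoxy-3-(methoxymethoxy)phenyl]propane-1,3-diol (1,3-syn) | O[C@H](C[C@@H](c1ccc(OC)c(OCOC)c1C/C=C(\C)CCC=C(C)C)O)c1c(Br)cc(OC)c(CC=C(C)C)c1OCOC | intermediate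
21 | (2S,4R)-2-[2-geranyl-4-methoxy-3-(methoxymethoxy)phenyl]-7-methoxy-5-(methoxymethoxy)-6-prenyl-3,4-dihydro-2H-chromen-4-ol (2,4-trans) | O[C@@H]1C[C@@H](c3ccc(OC)c(OCOC)c3C/C=C(\C)CCC=C(C)C)Oc2cc(OC)c(CC=C(C)C)c(OCOC)c21 | intermediate
22 | (2S)-2-[2-geranyl-4-methoxy-3-(methoxymethoxy)phenyl]-7-methoxy-5-(methoxymethoxy)-6-prenyl-2,3-dihydro-4H-chromen-4-one | O=C1C[C@@H](c3ccc(OC)c(OCOC)c3C/C=C(\C)CCC=C(C)C)Oc2cc(OC)c(CC=C(C)C)c(OCOC)c21 | intermediate
23 | (2S)-2-(2-geranyl-3-hydroxy-4-methoxyphenyl)-5-hydroxy-7-methoxy-6-prenyl-2,3-dihydro-4H-chromen-4-one (CNP0241771.1) | COc1ccc([C@@H]2CC(=O)c3c(cc(OC)c(CC=C(C)C)c3O)O2)c(C/C=C(\C)CCC=C(C)C)c1O | target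

## Step count and least certain steps

Total step count: 14. Longest linear sequence: 11 steps (steps 1 to 5, then 9 to 14); the ring B branch (steps 6 to 8) is three steps.

**Step 12 (key step).** The electron-rich C8a–Br bond, flanked by the substituted C4a, may be activated too slowly, so that protodebromination or base-induced loss of water from the doubly activated C4 benzylic carbinol overtakes ring closure. Fallback: a transition-metal-free elimination–addition closure from **20**. Excess lithium 2,2,6,6-tetramethylpiperidide in THF (−78 to 0 °C) removes the C8 proton, which is acidified by the adjacent bromine and methoxy group, and loss of bromide gives the C8–C8a aryne of the diol F1. The C2 alkoxide captures it at C8a, the aryne carbon remote from the methoxy group and the only one within reach of a six-membered ring, and protonation gives **21**, where the route resumes. The C2–O bond is again untouched.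

**Step 10.** The ortho-geranyl aryl group on the β-carbon and the twisted aroyl group may erode facial discrimination in the borylcupration, and the basic perborate medium may dehydrate some product back to the enone. Fallback from **17**: Juliá–Colonna epoxidation (poly-D-leucine, urea–hydrogen peroxide, DBU, THF) attacks only the electron-poor olefin and gives the trans-(2S,3R)-epoxy ketone F2. Sodium phenylseleno(triethoxy)borate, made from (PhSe)2 and NaBH4 in EtOH with AcOH, then cleaves only the Cα–O bond and returns the route at **19** with the benzylic C–O bond and its configuration intact.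

**Step 2.** O-alkylation of a hydrogen-bonded, ortho-acylated phenol by a tertiary electrophile may stall, or the ether may ionise back to the phenol. Fallback from **3**: allyl bromide and K2CO3 in DMF give 1-[2-(allyloxy)-6-bromo-4-methoxyphenyl]ethanone F3. Claisen rearrangement at 190 °C gives 1-(3-allyl-6-bromo-2-hydroxy-4-methoxyphenyl)ethanone F4, and cross-metathesis with 2-methylbut-2-ene using the second-generation Grubbs catalyst converts the allyl group to prenyl, rejoining at **7**. This replaces steps 2 to 4 with the same number of operations.

**Step 8.** Attack of the arylcopper at the tertiary allylic terminus (SN2'), E/Z erosion through an allyl-metal species, or homocoupling may lower the yield of linear E product. Fallback from **11**: bromine–lithium exchange and quench with 2-isopropoxy-4,4,5,5-tetramethyl-1,3,2-dioxaborolane give the aryl pinacol boronate F5. Coupling with **12** under Pd(PPh3)4 and K2CO3 in THF/H2O puts the aryl group on the less substituted end of the π-allyl palladium intermediate and returns at **15**, which is hydrolysed to **16** as in step 8.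

**Step 14.** Protic acid may cyclise the prenyl group onto the freed C5 phenol or the geranyl group onto the C3' phenol (chroman formation), or promote opening of ring C and loss of configuration at C2. Fallback from **22**: TMSOTf with 2,2'-bipyridyl in CH2Cl2 at 0 °C transfers the MOM groups to the pyridine and leaves the bis(trimethylsilyl) ether F6, which water hydrolyses to **23** without a strong protic acid being present.

## Further compounds

F1 | step 12 | C8–C8a aryne of diol 20, (1R,3S)-1-[3,4-didehydro-5-methoxy-7-(methoxymethoxy)-6-prenylphenyl-type aryne]-3-[2-geranyl-4-methoxy-3-(methoxymethoxy)phenyl]propane-1,3-diol | O[C@H](C[C@@H](c1ccc(OC)c(OCOC)c1C/C=C(\C)CCC=C(C)C)O)C1=C(OCOC)C(CC=C(C)C)=C(OC)C#C1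
F2 | step 10 | [(2S,3R)-3-[2-geranyl-4-methoxy-3-(methoxymethoxy)phenyl]oxiran-2-yl][6-bromo-4-methoxy-2-(methoxymethoxy)-3-prenylphenyl]methanone | O=C([C@H]1O[C@@H]1c2ccc(OC)c(OCOC)c2C/C=C(\C)CCC=C(C)C)c3c(Br)cc(OC)c(CC=C(C)C)c3OCOC
F3 | step 2 | 1-[2-(allyloxy)-6-bromo-4-methoxyphenyl]ethanone | CC(=O)c1c(Br)cc(OC)cc1OCC=C
F4 | step 2 | 1-(3-allyl-6-bromo-2-hydroxy-4-methoxyphenyl)ethanone | CC(=O)c1c(Br)cc(OC)c(CC=C)c1O
F5 | step 8 | 2-[6-(dimethoxymethyl)-3-methoxy-2-(methoxymethoxy)phenyl]-4,4,5,5-tetramethyl-1,3,2-dioxaborolane | COc1ccc(C(OC)OC)c(B2OC(C)(C)C(C)(C)O2)c1OCOC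
F6 | step 14 | (2S)-2-[2-geranyl-4-methoxy-3-(trimethylsilyloxy)phenyl]-7-methoxy-6-prenyl-5-(trimethylsilyloxy)-2,3-dihydro-4H-chromen-4-one | O=C1C[C@@H](c3ccc(OC)c(O[Si](C)(C)C)c3C/C=C(\C)CCC=C(C)C)Oc2cc(OC)c(CC=C(C)C)c(O[Si](C)(C)C)c21
A1 | alternative 1 | methyl 2-geranyl-3-hydroxy-4-methoxybenzoate | COC(=O)c1ccc(OC)c(O)c1C/C=C(\C)CCC=C(C)C
A2 | alternative 1 | 3-methoxyfuran | COc1ccoc1
A3 | alternative 1 | methyl (5E)-6,10-dimethylundeca-5,9-dien-2-ynoate | COC(=O)C#CC/C=C(\C)CCC=C(C)C
A4 | alternative 2 | (2S)-2-[2-geranyl-4-methoxy-3-(methoxymethoxy)phenyl]-5,7-dimethoxy-6-prenyl-2,3-dihydro-4H-chromen-4-one | O=C1C[C@@H](c3ccc(OC)c(OCOC)c3C/C=C(\C)CCC=C(C)C)Oc2cc(OC)c(CC=C(C)C)c(OC)c21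
A5 | alternative 2 | 2-[2-geranyl-4-methoxy-3-(methoxymethoxy)phenyl]-5,7-dimethoxy-4-methylidene-6-prenyl-4H-1,3-benzodioxine | C=C1OC(c3ccc(OC)c(OCOC)c3C/C=C(\C)CCC=C(C)C)Oc2cc(OC)c(CC=C(C)C)c(OC)c21
A6 | alternative 3 | 2-[2-geranyl-4-methoxy-3-(methoxymethoxy)phenyl]-5,7-dimethoxy-6-prenyl-4H-chromen-4-one | O=c1cc(-c3ccc(OC)c(OCOC)c3C/C=C(\C)CCC=C(C)C)oc2cc(OC)c(CC=C(C)C)c(OC)c12
A7 | alternative 3 | 1-ethynyl-2-geranyl-4-methoxy-3-(methoxymethoxy)benzene | C#Cc1ccc(OC)c(OCOC)c1C/C=C(\C)CCC=C(C)C
A8 | alternative 3 | 2-iodo-3,5-dimethoxy-4-prenylphenol | Oc1cc(OC)c(CC=C(C)C)c(OC)c1I
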